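Start from what is left: after 6.00 h the ash flask holds 46.0 % of its substrate, and after 6.00 h the cedar flask holds 36.5 %.

| flask | substrate | remark | time |
|---|---|---|---|
| ash | 0.028 M | run made earlier |  |
| cedar | 0.044 M | run made earlier |  |
| violet | 0.020 M |  | 8.0 h |
| red | 0.020 M |  | 24 h |
| amber | 0.020 M |  | 72 h |

| run | time / h | substrate / % | target / % | over-reaction product / % |
|---|---|---|---|---|
| ash | 1.33 | 80.6 | 0 | 0 |
| ash | 2.50 | 69.7 | 0.9 | 1.8 |
| ash | 4.00 | 56.8 | 2.8 | 0.4 |
| ash | 5.00 | 50.5 | 3.3 | 0 |
| ash | 6.00 | 46.0 | 2.7 | 0 |
| cedar | 0.500 | 87.7 | 0 | 0 |
| cedar | 1.00 | 76.6 | 0 | 0 |
| cedar | 2.00 | 64.5 | 1.9 | 1.2 |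
| cedar | 3.00 | 55.4 | 3.7 | 0 |
| cedar | 6.00 | 36.5 | 2.8 | 0.7 |

(readings scatter by 1 percentage point)

- a species is counted by the substrate in it: one homo dimer counts as two
- amounts and yields of target count crystals too
- given per volume of solution although it is solid: crystals
- steps under discussion: substrate + target -> 2 target; substrate -> target; target -> over-reaction product; 2 substrate -> homo dimer; crystals <-> target

* which of these there is most of at the end, counted by the substrate in it, violet (substrate / over-reaction product / target)
* which of these there is most of at the end, counted by the substrate in it, red (substrate / over-reaction product / target)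
* which of these there is most of at the end, counted by the substrate in it, amber (substrate / over-reaction product / target)
* the largest of these amounts at the end, in percent of the substrate charged, violet
* the largest of these amounts at the end, in percent of the substrate charged, red
* the largest of these amounts at the end, in percent of the substrate charged, amber

Take first-order loss as the zero of the scale: there, every charge keeps the same percentage at the same hour. But cedar, with the heavier charge, keeps less than ash, and the gap of 9.5 percentage points stands against a scatter of 1 point. So try second-order loss, where the fraction left, f, obeys: one over f, less one, equals s·c·t, with c the charge and t the time. Ash gives 0.116 M⁻¹ min⁻¹ for s, cedar 0.110 M⁻¹ min⁻¹. Call their mean, 0.113 M⁻¹ min⁻¹, the pairing slope, the rise per minute of one over the substrate concentration.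

Object that two late readings prove no line. Then read ash earlier: at 4.00 h it gives 0.113 M⁻¹ min⁻¹, close to its late value. Object next that the lost substrate must appear somewhere. In ash, 54.0 % has gone at 6.00 h, while target reads 2.7 % and over-reaction product 0 %, so the loss lies in something unread, and the homo dimer, made from two substrates, suits a square law.

Now reckon the substrate left: 47.9 % in violet, 23.5 % in red, 9.28 % in amber. Hold the amber figure loosely, since amber runs far beyond the readings. The slope says nothing of target, so I name substrate as leader in violet and red and leave amber open.

The forecast, using a slope of 6.6 per molar and per hour where mine is told per minute, and holding that “homo dimerisation is the main sink”, names substrate at 48 % for violet, substrate at 24 % for red and target at 13 % for amber. Its substrate figure for amber is 9.5, close to mine.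

The flasks give substrate at 47.6 % in violet, substrate at 21.3 % in red, and target at 13.2 % in amber, with substrate there at 6.35 %.

    substrate + target → 2 target (k = 0.813 M⁻¹ min⁻¹)
    substrate → target (k = 6.58 × 10⁻⁶ min⁻¹)
    target → over-reaction product (k = 3.43 × 10⁻⁴ min⁻¹)
    2 substrate → homo dimer (k = 0.0524 M⁻¹ min⁻¹)
    crystals ⇌ target, rate k5*(cs5 - [target]) while solid is left; crystals form when [target] > cs5 (solubility = 0.210 mM, k = 0.221 min⁻¹)

Cut amber back to the time of violet and its substrate stands at 47.6 %, not 6.35 %: the longer time is the main reason for amber's low substrate, and the homo dimer step is a part of that loss. The pairing slope gave 47.9 % for violet, and it runs above the flask later, with 9.28 % against 6.35 % in amber. On the neighbour of red charged with 0.012 M, the slope gives 33.9 % left after 24 h; that flask holds 30.5 %.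

The numbers in the tables stem from a simulated flask for substances that don't exist; scatter was added.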